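Take the logarithm of the share of substrate not yet turned into target, and read its slope against time.

| flask | substrate | solid reagent | free catalyst | remark | time |
|---|---|---|---|---|---|
| Saturday's | 0.13 M | 1.8 equiv | 0.2 mol% (in portions, 3) | run made earlier; portions every 4.0 min |  |
| Sunday's | 0.30 M | 1.8 equiv | 0.2 mol% (in portions, 3) | run made earlier; portions every 4.0 min |  |
| midnight | 0.20 M | 1.80 equiv | 0.2 mol% (in portions, 3) | the portions of free catalyst follow each other after 4.0 min, the first at the start | 40 min |
| noon | 0.20 M | 1.80 equiv | 0.2 mol% | everything together at the start | 12 min |

| run | time / min | target / % |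
|---|---|---|
| Saturday's | 3.00 | 2 |
| Saturday's | 8.00 | 8 |
| Saturday's | 15.0 | 29 |
| Saturday's | 25.0 | 48 |
| Sunday's | 2.00 | 3 |
| Sunday's | 4.00 | 11 |
| Sunday's | 10.0 | 30 |
| Sunday's | 25.0 | 67 |

(each reading ± 2 percentage points)

* the winner by amount of target, in percent of the substrate charged; "neither" if no more than 2 percentage points parts them (midnight / noon / neither)
* how much target is there at the end, in percent of the substrate charged: midnight
* how much target is there at the end, in percent of the substrate charged: noon

- given per volume of solution although it is solid: solid reagent
- at the start none of the solid reagent is in solution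

I took free catalyst to turn substrate into target while the solid reagent goes into solution. I read the slope from 8.00 min to 25.0 min in Saturday's run as 0.0336 min⁻¹, and from 4.00 min to 25.0 min in Sunday's run as 0.0472 min⁻¹. Working in powers of ten, and with the equivalents and the loading on the substrate the same in both runs, these two readings made the slope grow as c(substrate) to the power 0.409. So at c(substrate) = 0.20 M I put the running constant, the slope of that logarithm against time, at 0.0400 min⁻¹.

I started each clock at the mean arrival of the catalyst, which is 4.00 min in midnight and the start in noon. My reckoning then gave 76.3 % for midnight and 38.1 % for noon.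

The forecast named midnight as the winner, with 75 % for midnight and 28 % for noon, saying “only 12 min is available and dissolution caps it”. My noon stood higher than the forecast's.

The flasks gave 73.5 % for midnight and 41.6 % for noon, so midnight won.

    substrate + catalyst intermediate A → catalyst intermediate B (k = 2.69 M⁻¹ s⁻¹)
    substrate ⇌ dormant form (K = 0.850, k = 3.16 × 10⁻⁴ s⁻¹)
    catalyst intermediate B → free catalyst + target (k = 63.6 s⁻¹)
    partner + free catalyst → catalyst intermediate A (k = 81.4 M⁻¹ s⁻¹)
    solid reagent ⇌ partner, rate k5*(cs5 - [partner]) while solid is left; crystals form when [partner] > cs5 (solubility = 0.120 M, k = 0.00193 s⁻¹)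
    partner + free catalyst → spent catalyst (k = 0.00130 M⁻¹ s⁻¹)

In noon at 5.35 min, partner, the dissolved form of the solid reagent, was being made 1.41 times as fast as it was used up, each step taken net, and by 12.0 min c(partner) stood at 0.0463 M. At that same time in noon, catalyst intermediate A, the resting state, held 93.4 % of the catalyst, and its step with substrate gave substrate a half-life of 12 min. For the flask noon left until 20 min, the running constant gives 55.1 %, and that flask held 58.4 % of target.

All runs were generated by integration with made-up constants, and the scatter is random.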